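**Remark on the chemistry (assumptions).** The SMILES is read as the palmitate of natural (−)-loliolide, (6S,7aR), with the C6 oxygen cis to the C7a methyl and trans to the ring oxygen. The sense of induction in step 3 is assigned by analogy with the Hajos–Parrish ketol; if it proved opposite, the antipodal catalyst would be used and nothing else in the route would change.

## Analysis of the target

The target 14 is the C16 ester of a 5,6,7,7a-tetrahydro-1-benzofuran-2(4H)-one (O1, C2, C3, C3a, C4–C7, C7a). A butenolide (O1–C2(=O)–C3H=C3a–C7a) is fused across C3a–C7a to a cyclohexane that carries a gem-dimethyl quaternary carbon (C4), a secondary acyloxy carbon (C6) and a fully substituted oxygenated carbon (C7a: CH3, O1, C3a, C7).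

The two stereocentres are 6S and 7aR and are 1,3-related across C7. O1 must lie in the butenolide plane, so the C7a methyl is axial. The cis C6 oxygen is then axial too, syn to the axial C4 methyl, so the ester sits in a 1,3-diaxial cleft.

This makes C6 easy to set from a C6 ketone, because a hydride can come from the open face, and hard to set by SN2 inversion. C7a, a tetrasubstituted carbinol carbon without hydrogen, is the real stereochemical problem.

Two features invite the strategy. First, O1, C2, C3, C3a, C7a and the C7a methyl are a 2-methylfuran at a higher oxidation level, with the furan α-carbon turned into the stereocentre. Second, C7a is β to C6, so at the ketone level the C7–C7a bond is an aldol bond.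

Sensitive groups are the butenolide (conjugate addition, saponification), the palmitate (base) and, at the ketone level, the β-acyloxy ketone C6(=O)–C7–C7a–O1. The last can open by E1cB (retro-oxa-Michael) and so endanger C7a.

The synthesis is hard because C3a is flanked by two fully substituted carbons, so adding the lactone carbons to a preformed ring is awkward. No cheap chiral compound carries C7a ready-made.

## Retrosynthetic reasoning

**C6–O acyl bond (14 ⇒ 12 + 13).** The ester is cut last. 12 is the parent alcohol and 13 brings all sixteen chain carbons. Acylation proceeds with retention, so no inversion is needed at the hindered axial position.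

**C6–H bond (12 ⇒ 11).** The carbinol is taken back to the ketone 11. The two axial methyl groups at C4 and C7a shield one face of C6, so a bulky hydride should enter from the other face and place the oxygen cis to the C7a methyl, as required. The stereochemical problem thereby shrinks to one centre, C7a.

**C7–C7a bond, the key disconnection (11 ⇒ 8).** In 11 the lactone oxygen is β to the C6 carbonyl, so C7–C7a is an aldol bond between a methyl ketone (C6, C7) and a ketone at C7a. That ketone, with its cis carboxylic acid, is the open tautomer 9 of the achiral, monocyclic γ-hydroxybutenolide 8. The forward reaction must close the carbocycle, set C7a enantioselectively and re-close the lactone. A chiral amino acid catalyst is asked to do this in one operation through the hydroxy acid 10. The cut is made here because it removes the only ring that needs building and the only stereocentre that needs a catalyst. What is left behind has no stereocentre of consequence.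

**Dearomatization (8 ⇒ 6).** The hydroxybutenolide 8 is the [4+2] photooxygenation product of the 2,3-disubstituted furan 6, by way of the endoperoxide 7. The furan oxygen becomes O1, the methyl-bearing α-carbon becomes C7a, the free α-carbon becomes C2 and the two β-carbons become C3a and C3. The flat heteroarene supplies the whole butenolide with the correct Z relationship between carbonyl and C7a built in. No olefination at the hindered C3a is ever needed.

**C3a–C4 bond (6 ⇒ 1 + 2).** The side chain of 6 is the conjugate adduct of a 3-furyl metal derived from 1 with the enone 2. The β-carbon of 2 becomes the gem-dimethyl carbon C4, its α-carbon C5, its carbonyl C6 and its methyl C7. The metalated forms 3 and 4 and the silyl enol ether 5 are passed through without isolation.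

## Alternatives that were turned down

**Alternative 1:** the textbook route.
- Disconnection: the two lactone carbons are cut from C3a of the chiral-pool hydroxy ketone A1. The C7a–O1 bond is cut back to an alkene oxidation of the β,γ-unsaturated acid A2.
- Forward key step: olefination of the protected ketone, deconjugation to A2, then face-selective epoxidation or selenolactonization and elimination to 12.
- Why turned down:
  - The carbonyl of A1 lies between a quaternary and a tertiary carbon, so olefination is slow and needs forcing conditions.
  - The oxidant must attack anti to the C6 oxygen. A free hydroxyl would direct it to the wrong face, so a protecting group is required and the selectivity rests on remote sterics alone.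
  - The enantiopurity is bought and one stereocentre of A1 is destroyed on the way.
  - The count comes to seven or eight steps.

**Alternative 2:** C7a–O1 by oxa-Michael addition.
- Disconnection: C7a–O1 is cut to the achiral dienone acid A4, reached from the commodity enedione A3 by two-carbon homologation at its hindered carbonyl.
- Forward key step: enantioselective lactonization of A4, or a dynamic reduction of the racemate F1 that racemises through A4.
- Why turned down:
  - A4 needs mono-protection of A3, acetylide addition, rearrangement and hydrolysis, with uncontrolled alkene geometry. That is four steps to reach what 8 reaches in two.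
  - The stereo-determining event would be the addition of a weakly nucleophilic carboxylate to a β,β-disubstituted enone. It is nearly thermoneutral and reversible by the same E1cB path, so kinetic selectivity would erode.
  - A dynamic reduction would need a catalyst that distinguishes the enantiomers of a ketone whose two α-methylene groups are both neopentyl.
  - No skeletal bond is formed.

**Alternative 3:** both rings from an acyclic chain.
- Disconnection: C3a–C7a and O1–C2 are cut together to the keto ynoate A5.
- Forward key step: reductive ketyl–ynoate cyclization (or a carbene-catalysed homoenolate annulation of the corresponding ynal) followed by lactonization, then desilylation and acylation to 14.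
- Why turned down:
  - A5 needs a quaternary propargylic carbon, an asymmetric aldol and a protecting group, at least six steps. That is more than the whole chosen route.
  - The configuration at C7a would depend on whether methyl or the metal-bound oxygen sits axial in the chair transition state, which nothing in A5 controls.
  - The geometry of the new C3=C3a bond is set by an unselective protonation, and only the Z isomer lactonizes.

Key step: step 3

## Route

Step 1
Reactants: 1 3-bromo-2-methylfuran; 2 mesityl oxide (4-methylpent-3-en-2-one)
Product: 6 4-methyl-4-(2-methylfuran-3-yl)pentan-2-one, via furyllithium 3 (not isolated), via furylmagnesium bromide 4 (not isolated), via silyl enol ether 5 (not isolated)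
Conditions: n-BuLi, THF, −78 °C; MgBr2·OEt2, −78 °C; then CuBr·SMe2 (10 mol %), TMSCl, DMPU, 2, −78 → −30 °C; 1 M HCl, 0 °C
Reagents that add atoms: none
Why: Bromine–lithium exchange at −78 °C keeps the metal at C3, and copper-catalysed, chlorosilane-accelerated conjugate addition of the Grignard reagent is the established way to build a quaternary carbon on a β,β-disubstituted enone; brief acid work-up cleaves the enol ether. No stereocentre is formed.

Step 2
Reactants: 6 4-methyl-4-(2-methylfuran-3-yl)pentan-2-one
Product: 8 (±)-5-hydroxy-5-methyl-4-(2-methyl-4-oxopentan-2-yl)furan-2(5H)-one, via furan endoperoxide 7 (not isolated)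
Conditions: O2, hν (white LED), tetraphenylporphyrin (cat.), iPr2NEt, CH2Cl2, −78 °C; cold aqueous citric acid wash
Reagents that add atoms: dioxygen, O=O
Why: Singlet oxygen adds [4+2] across the furan α-carbons, and the hindered base removes the only bridgehead hydrogen (Kornblum–DeLaMare fragmentation), so the carbonyl appears at the former free α-carbon and the hemiketal at the methyl-bearing one. The hemiketal centre is labile through ring–chain tautomerism and is of no consequence.

Step 3
Reactants: 8 (±)-5-hydroxy-5-methyl-4-(2-methyl-4-oxopentan-2-yl)furan-2(5H)-one
Product: 11 (7aR)-4,4,7a-trimethyl-5,7a-dihydro-1-benzofuran-2,6(4H,7H)-dione, via open keto acid 9 (not isolated), via aldol hydroxy acid 10 (not isolated)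
Conditions: (R)-proline (20 mol %), DMSO, 23 °C
Reagents that add atoms: none
Why: Proposed new method: an enantioface-selective, proline-catalysed intramolecular aldol onto the ketone that a γ-hydroxybutenolide unmasks by ring–chain tautomerism, followed by lactonization; the closest known reaction type is the Hajos–Parrish–Eder–Sauer–Wiechert ketol cyclization. The catalyst condenses with the unhindered methyl ketone of 9 to an enamine on the methyl side (C7), which attacks the C7a carbonyl while the proline carboxylic acid hydrogen-bonds that carbonyl. The carbocycle closes in a 6-(enolendo)-exo-trig mode with the same topology as the Hajos–Parrish ketol (three atoms between acceptor carbon and enamine carbon, tertiary carbinol formed). The hydroxy acid 10 then closes the lactone by 5-exo-trig attack on the cis carboxyl group, whose Z geometry is inherited from the furan, and this traps the aldol irreversibly. C7a is the only new stereocentre and is catalyst-controlled: mapping the tether, the nucleophilic carbon and the passive substituent onto the Hajos ketol, where (S)-proline gives the 3aS carbinol, predicts 7aS from (S)-proline and therefore 7aR from (R)-proline. Regioselectivity (C7 as donor and not the C7a methyl; aldol and not Michael addition at C3) should follow because the C7a ketone is largely masked as the hemiketal and because only the desired aldol is drained by lactonization. The configuration of 11 should hold under the conditions because its ketone is flanked by two fully substituted β-carbons and condenses with the catalyst far more slowly than the methyl ketone of 9, which disfavours the retro-oxa-Michael pathway.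

Step 4
Reactants: 11 (7aR)-4,4,7a-trimethyl-5,7a-dihydro-1-benzofuran-2,6(4H,7H)-dione
Product: 12 (6S,7aR)-6-hydroxy-4,4,7a-trimethyl-5,6,7,7a-tetrahydro-1-benzofuran-2(4H)-one
Conditions: L-Selectride, THF, −78 °C; AcOH quench
Reagents that add atoms: none
Why: Substrate-controlled ketone reduction: the bulky hydride should attack C6 from the face opposite the two syn-axial methyl groups at C4 and C7a (equatorial attack), giving the axial alcohol cis to the C7a methyl, which is 6S. The fully substituted β-carbon of the butenolide and the low temperature should protect the lactone.

Step 5
Reactants: 12 (6S,7aR)-6-hydroxy-4,4,7a-trimethyl-5,6,7,7a-tetrahydro-1-benzofuran-2(4H)-one; 13 palmitoyl chloride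
Product: 14 (6S,7aR)-4,4,7a-trimethyl-2-oxo-2,4,5,6,7,7a-hexahydro-1-benzofuran-6-yl hexadecanoate
Conditions: 13, pyridine, DMAP (cat.), CH2Cl2, 0 → 23 °C
Reagents that add atoms: none
Why: DMAP-catalysed acylation takes place at oxygen with retention, so both stereocentres are untouched; the acylpyridinium is reactive enough for the hindered axial alcohol.

## Compound list

1 | 3-bromo-2-methylfuran | Cc1occc1Br | starting material
2 | mesityl oxide (4-methylpent-3-en-2-one) | CC(=O)C=C(C)C | starting material
3 | (2-methylfuran-3-yl)lithium | Cc1occc1[Li] | intermediate (not isolated)
4 | (2-methylfuran-3-yl)magnesium bromide | Cc1occc1[Mg]Br | intermediate (not isolated)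
5 | trimethyl{[4-methyl-4-(2-methylfuran-3-yl)pent-2-en-2-yl]oxy}silane (E/Z mixture) | CC(O[Si](C)(C)C)=CC(C)(C)c1ccoc1C | intermediate (not isolated)
6 | 4-methyl-4-(2-methylfuran-3-yl)pentan-2-one | CC(=O)CC(C)(C)c1ccoc1C | intermediate
7 | 4-methyl-4-(1-methyl-2,3,7-trioxabicyclo[2.2.1]hept-5-en-6-yl)pentan-2-one (racemic) | CC(=O)CC(C)(C)C1=CC2OOC1(C)O2 | intermediate (not isolated)
8 | (±)-5-hydroxy-5-methyl-4-(2-methyl-4-oxopentan-2-yl)furan-2(5H)-one | CC(=O)CC(C)(C)C1=CC(=O)OC1(C)O | intermediate
9 | (2Z)-3-acetyl-4,4-dimethyl-6-oxohept-2-enoic acid | OC(=O)/C=C(\C(C)=O)C(C)(C)CC(C)=O | intermediate (not isolated)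
10 | (2Z)-2-[(2R)-2-hydroxy-2,6,6-trimethyl-4-oxocyclohexylidene]acetic acid | O=C1CC(C)(C)/C(=C/C(O)=O)[C@@](O)(C)C1 | intermediate (not isolated)
11 | (7aR)-4,4,7a-trimethyl-5,7a-dihydro-1-benzofuran-2,6(4H,7H)-dione | O=C1CC(C)(C)C2=CC(=O)O[C@]2(C)C1 | intermediate
12 | (6S,7aR)-6-hydroxy-4,4,7a-trimethyl-5,6,7,7a-tetrahydro-1-benzofuran-2(4H)-one, (−)-loliolide | O[C@H]1CC(C)(C)C2=CC(=O)O[C@]2(C)C1 | intermediate
13 | palmitoyl chloride (hexadecanoyl chloride) | CCCCCCCCCCCCCCCC(Cl)=O | starting material
14 | (6S,7aR)-4,4,7a-trimethyl-2-oxo-2,4,5,6,7,7a-hexahydro-1-benzofuran-6-yl hexadecanoate | CCCCCCCCCCCCCCCC(=O)O[C@H]1CC(C)(C)C2=CC(=O)O[C@]2(C)C1 | target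

## Step count and risk

Total step count: 5. Longest linear sequence: 5 (1 → 6 → 8 → 11 → 12 → 14).

**Step 3 (key step, proposed new method).** The most likely failures are weak enantioface discrimination at the C7a ketone and erosion of the configuration by amine-induced elimination and re-addition of the carboxylate. The conversion may also be slow because the acceptor ketone is mostly masked as the hemiketal. Traces of amine base carried over from step 2 could cause a racemic background cyclization.

Fallback, by known chemistry: it sets out from 8. Pyrrolidine and acetic acid (catalytic, toluene) or KOH in methanol followed by acidification should close the ring without stereocontrol to the racemic dione F1. L-Selectride then gives racemic loliolide F2. Esterification with (S)-O-methylmandelic acid (DCC, DMAP) gives the diastereomeric esters F3 (6S,7aR) and F4 (6R,7aS), which are separated by chromatography or crystallization. Methanolysis of F3 (K2CO3, MeOH) returns to the route at 12.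

**Step 1.** 1,2-Addition or enolization of 2 may compete with conjugate addition at the hindered β-carbon. The 3-metalated furan may also isomerize to the more stable α-metalated species if the temperature rises.

Fallback: it sets out from 1. Bromine–lithium exchange and quenching with acetone give the tertiary alcohol F5. Its Lewis-acid-catalysed SN1 substitution with 2-(trimethylsilyloxy)propene (catalytic BF3·OEt2 or Bi(OTf)3, CH2Cl2, low temperature) builds the same quaternary carbon from a furan-stabilised cation and comes back to the route at 6.

**Step 2.** The endoperoxide may fragment along other paths (over-oxidation, rearrangement to ring-opened peroxides) if the proton removal is slow. The base may also trigger premature, racemic ring closure of the product.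

Fallback: it sets out from 6. Electrophilic oxidative ring opening with NBS in buffered aqueous acetone gives the Z enedione aldehyde F6. Pinnick oxidation (NaClO2, NaH2PO4, 2-methylbut-2-ene) converts it into the acid 9, which closes spontaneously, and the route is rejoined at 8.

**Step 4.** Conjugate hydride addition to the butenolide or attack on the lactone carbonyl may compete. Facial selectivity may also be incomplete if the ring leaves the chair in which both methyl groups shield the same face.

Fallback: it sets out from 11. Luche reduction (NaBH4, CeCl3, MeOH, −78 °C) is selective for the ketone and would give 12 together with its C6 epimer F7. The two are separated, and F7 is re-oxidised with Dess–Martin periodinane to 11 and recycled, so that the material converges on 12.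

## Further compounds

F1 | step 3 | racemic 4,4,7a-trimethyl-5,7a-dihydro-1-benzofuran-2,6(4H,7H)-dione | O=C1CC(C)(C)C2=CC(=O)O[C@]2(C)C1.O=C1CC(C)(C)C2=CC(=O)O[C@@]2(C)C1
F2 | step 3 | racemic (6S*,7aR*)-6-hydroxy-4,4,7a-trimethyl-5,6,7,7a-tetrahydro-1-benzofuran-2(4H)-one | O[C@H]1CC(C)(C)C2=CC(=O)O[C@]2(C)C1.O[C@@H]1CC(C)(C)C2=CC(=O)O[C@@]2(C)C1
F3 | step 3 | (6S,7aR)-4,4,7a-trimethyl-2-oxo-2,4,5,6,7,7a-hexahydro-1-benzofuran-6-yl (2S)-2-methoxy-2-phenylacetate | CO[C@H](C(=O)O[C@H]1CC(C)(C)C2=CC(=O)O[C@]2(C)C1)c1ccccc1
F4 | step 3 | (6R,7aS)-4,4,7a-trimethyl-2-oxo-2,4,5,6,7,7a-hexahydro-1-benzofuran-6-yl (2S)-2-methoxy-2-phenylacetate | CO[C@H](C(=O)O[C@@H]1CC(C)(C)C2=CC(=O)O[C@@]2(C)C1)c1ccccc1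
F5 | step 1 | 2-(2-methylfuran-3-yl)propan-2-ol | CC(C)(O)c1ccoc1C
F6 | step 2 | (2Z)-3-acetyl-4,4-dimethyl-6-oxohept-2-enal | O=C/C=C(\C(C)=O)C(C)(C)CC(C)=O
F7 | step 4 | (6R,7aR)-6-hydroxy-4,4,7a-trimethyl-5,6,7,7a-tetrahydro-1-benzofuran-2(4H)-one | O[C@@H]1CC(C)(C)C2=CC(=O)O[C@]2(C)C1
A1 | alternative 1 | (4R,6R)-4-hydroxy-2,2,6-trimethylcyclohexan-1-one | C[C@@H]1C[C@@H](O)CC(C)(C)C1=O
A2 | alternative 1 | 2-[(4R)-4-hydroxy-2,6,6-trimethylcyclohex-1-en-1-yl]acetic acid | OC(=O)CC1=C(C)C[C@@H](O)CC1(C)C
A3 | alternative 2 | 2,6,6-trimethylcyclohex-2-ene-1,4-dione | CC1=CC(=O)CC(C)(C)C1=O
A4 | alternative 2 | (2Z)-2-(2,6,6-trimethyl-4-oxocyclohex-2-en-1-ylidene)acetic acid | OC(=O)/C=C1\C(C)=CC(=O)CC1(C)C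
A5 | alternative 3 | ethyl (6S)-6-[(tert-butyldimethylsilyl)oxy]-4,4-dimethyl-8-oxonon-2-ynoate | CCOC(=O)C#CC(C)(C)C[C@H](O[Si](C)(C)C(C)(C)C)CC(C)=O
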